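No constant was given to me, so I looked in the readings for one ratio: how a Q divides between D and Z.

| flask | X | D | Z | temperature | remark | time |
|---|---|---|---|---|---|---|
| east | 0.20 M | 0.80 M | 0.16 M | 35 °C | run made earlier |  |
| west | 0.20 M | 1.1 M | 0.16 M | 50 °C | run made earlier |  |
| north-east | 0.20 M | 1.8 M | 0.16 M | 35 °C | run made earlier |  |
| theta | 0.20 M (fed, over 2.0 h) | 0.800 M | 0.160 M |  | the addition at 30 °C, then warmed to 50 °C; the feed brings no volume worth counting | 2.5 h |
| alpha | 0.20 M | 0.800 M | 0.160 M (fed, over 2.0 h) | 50 °C | all else is in the flask from the start; the feed brings no volume worth counting | 2.5 h |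
| delta | 0.20 M | 0.800 M | 0.160 M | 50 °C | everything together at the start | 2.5 h |
| beta | 0.20 M (fed, over 2.0 h) | 0.800 M | 0.160 M | 50 °C | all else is in the flask from the start; the feed brings no volume worth counting | 2.5 h |

east run (percent of the X charged)

| time / h | E / % | G / % | X / % |
|---|---|---|---|
| 0.250 | 0 | 0 | 99.1 |
| 0.500 | 0.1 | 0.6 | 99.6 |
| 1.33 | 0.8 | 1.1 | 98.6 |
| 3.00 | 0.8 | 1.3 | 96.1 |

west run (percent of the X charged)

| time / min | E / % | G / % | X / % |
|---|---|---|---|
| 15.0 | 0.5 | 0.9 | 97.3 |
| 40.0 | 1.3 | 3.1 | 92.9 |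
| 80.0 | 4.1 | 6.0 | 86.8 |
| 120 | 6.5 | 8.9 | 80.4 |

north-east run (percent of the X charged)

| time / h | E / % | G / % | X / % |
|---|---|---|---|
| 1.00 | 0 | 0.9 | 98.5 |
| 2.00 | 0.1 | 2.0 | 97.7 |
| 3.00 | 0.4 | 2.5 | 96.1 |
| 4.00 | 1.0 | 3.2 | 94.7 |

(scatter of a reading: 0.3 percentage points)

- in percentages every species weighs as the X in it: one L counts as two
- on the list of suspects stand: D + Q -> G; X + G -> L; X -> Q; Z + Q -> E; D <-> J

* the flask that comes out highest in amount of E, in percent of the X charged, or "all alike" when all lie within 1.5 percentage points (theta / alpha / delta / beta / all alike)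
* E at the end, in percent of the X charged, theta
* E at the end, in percent of the X charged, alpha
* E at the end, in percent of the X charged, delta
* E at the end, in percent of the X charged, beta

How does Q split? My zero was even odds, 1, as much E as G. In west at 120 min I read E 6.5%, G 8.9% and a gap in the balance of 4.20%. I counted the gap as L, so half of it had once been G, and the G side came to 11.0%. West stood at 50 °C, like delta, so I divided its E over G by its Z charged per D charged and got a selectivity factor, on charged amounts, of 4.06, a reading that carries the scatter of the run. With these charges that gave the odds 0.813, E formed per G formed from Q, with Z at its full charge. So I took the share of Q going to E as 44.8%.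

How much X passed through Q? By these readings west passed 17.5%, a first-order rate of 0.0962 h⁻¹. So I reckoned that delta passed 21.4%, with E at 9.58%.

What does each feed change? In beta, fed X stayed 1.50 h on average, so I reckoned that 13.4% passed, with E at 6.02%. In alpha, the Z fed, counted as if none were used, averaged 60.0% of its charge, so I lowered the odds to 0.488 and reckoned E at 7.00%. Theta was fed cold, and I counted its warm 0.500 h, which gave a reckoned E of 2.10%. My reckoning put delta highest, by 2.6 percentage points.

The forecast also named delta, holding that “E/G scales as Z/D”, but its figures differ from mine: delta 9%, alpha 6%, beta 6.5%, theta 2.2%.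

The flasks gave delta 9.24%, alpha 6.91%, beta 5.56%, theta 1.61%.

    D + Q → G (k = 5.30 L mol⁻¹ h⁻¹, Ea = 60.0 kJ mol⁻¹)
    X + G → L (k = 1.10 L mol⁻¹ h⁻¹, Ea = 86.0 kJ mol⁻¹)
    X → Q (k = 0.100 h⁻¹, Ea = 115 kJ mol⁻¹)
    Z + Q → E (k = 14.0 L mol⁻¹ h⁻¹, Ea = 81.0 kJ mol⁻¹)
    D ⇌ J (K = 0.740, k = 1.90 h⁻¹, Ea = 92.0 kJ mol⁻¹, ΔH = −90.0 kJ mol⁻¹)
    (constants at 50 °C)

In delta at 2.50 h, E over G plus half of L stood at 0.846, against my odds of 0.813. The neighbour is theta read at 10 h, with 8.00 h warm, so I reckoned 53.7% of X through Q. Z stood at 71% of its charge by then, and the mean of start and end lowered the odds to 0.696. That gave E 22.0%. Theta at 10 h held 22.9% of E.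

The runs come from a simulation with made-up constants; scatter was added.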